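(Readings and results were computed for an exercise, and the scatter is random.)

If every unit of starting material takes two partners, as the name bis adduct says, the leftover in the theta run is 1.30 M of partner, and its last reading of bis adduct is 0%, while the epsilon run ends 0.240 M short, so on that supposition partner is the limiting reagent there. We suppose that leftover partner carries bis adduct further.

in all of them: starting material 0.40 M

|  | partner | remark | time |
|---|---|---|---|
| epsilon | 0.56 M (in portions, 3) | run made earlier; portions every 3.0 s |  |
| theta | 2.1 M (in portions, 3) | run made earlier; portions every 3.0 s |  |
| Thursday's | 0.480 M (in portions, 3) | the portions of partner follow each other after 3.0 s, the first at the start | 6.0 min |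
| Wednesday's | 1.00 M (in portions, 3) | the portions of partner follow each other after 3.0 s, the first at the start | 6.0 min |
| Saturday's | 1.60 M (in portions, 3) | the portions of partner follow each other after 3.0 s, the first at the start | 6.0 min |

| run | time / min | bis adduct / % |
|---|---|---|
| epsilon | 0.500 | 18.5 |
| epsilon | 0.667 | 19.2 |
| epsilon | 1.00 | 18.8 |
| epsilon | 1.50 | 19.2 |
| epsilon | 2.50 | 18.3 |
| epsilon | 4.00 | 18.8 |
| epsilon | 6.00 | 19.6 |
| theta | 0.333 | 2.4 |
| theta | 1.00 | 0.3 |
| theta | 1.50 | 0 |
| theta | 2.50 | 0.5 |
| theta | 4.00 | 0.7 |
| theta | 5.00 | 0 |
| theta | 6.00 | 0 |

(scatter of a reading: 0.5 percentage points)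



- amount of bis adduct at the end, in percent of the starting material charged, for each flask in turn (Thursday's, Wednesday's, Saturday's)

Our zero of the scale is the statistical case. Partner lands at random on the units, with load n = c(partner)/c(starting material), and the share holding exactly two is n squared times e to the minus n, halved. The epsilon readings scatter about one level, so we take their mean:

epsilon: n = 1.40, statistical share 24.2%, mean reading 18.9%

Their ratio, 0.783, is our retention ρ, the reading over the statistical share. There are two ways to Thursday's flask:

retention: n = 1.20, statistical share 21.7%, times ρ gives 17.0%

square law, the epsilon mean scaled by the load squared: 13.9%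

They part. The square law needs a load far below one, and Thursday's load is above one; on theta it gives 266%, more than the charge. So the square law cheats here.

Retention has its own test on theta:

n = 5.25, ρ times statistical share 5.66%, mean reading 0.557%

On the theta run, then, the retention figure stands above the mean reading. We commit to 17.0% for Thursday's, and treat 20.1% for Wednesday's and 11.5% for Saturday's as upper figures.

The forecast gives 19%, 10% and 0.6%, a different row from ours, taking it that “each portion is consumed instantly”.

The flasks give 16.9% on Thursday's, 16.4% on Wednesday's and <0.001% on Saturday's.

    starting material + partner → first product (k = 1.10 M⁻¹ s⁻¹)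
    partner + first product → bis adduct (k = 4.20 M⁻¹ s⁻¹)
    partner + bis adduct → triple product (k = 0.760 M⁻¹ s⁻¹)
    partner + triple product → tetra adduct (k = 1.30 M⁻¹ s⁻¹)
    bis adduct ⇌ isomer of the product (K = 1.30, k = 0.260 s⁻¹)
    2 starting material → homo dimer (k = 0.0890 M⁻¹ s⁻¹)

Thursday's retention comes out at 0.779, level with the 0.783 of the epsilon run. Wednesday's, with statistical share 25.7%, has a retention of 0.638, lower than Thursday's, and its tetra adduct stands at 35.3% against 3.73% on Thursday's.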